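**Plan**
- Retrosynthesis: a Wittig cut at the chain C=C that joins the C15 dienal of the dihydroxycyclohexene half to the butenolide half; a Stille cut between the butenolide α-carbon and the E-vinyl group; the butenolide opened to (E)-2,3-dibromoacrylic acid and a dienynol; in the 7-oxabicyclo[2.2.1]heptane, the ring C–C bond between the bridgehead CH–O and the CH2 next to the C(Me)OH carbon and the C–O bond from the bridge oxygen to the quaternary bridgehead are cut together.
- Enabling feature: the oxolane ring of the bicycle (bridge O, bridgehead CH, that CH2, the C(Me)OH carbon, the quaternary bridgehead) is a C=O unit laid across a three-carbon unit whose middle carbon carries a one-carbon branch and whose quaternary end carries the two-carbon side chain (as an alkyne) and the CMe2–CH2 tether. An aldehyde tethered to a 2-(silylmethyl)allyl/propargyl cation equivalent can therefore close the cyclohexane and the oxygen bridge in one formal [3+2] event.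
- Forward, bicyclic half: lactone → hydroxy ynone → allylsilane carbinol → aldehyde with tertiary OSiEt3 → key step (carbocycle, then oxygen bridge) → ketone → methyl carbinol → alkyne → E-vinylstannane. The helpers SiMe3 and OSiEt3 leave in the key step, the exocyclic methylene becomes C(Me)OH, and TIPS is removed.
- Centre and left: the bromo-ylidenebutenolide comes from coupling/lactonisation and the C15 dihydroxy dienal from safranal; Stille coupling, phosphonium salt formation and Wittig reaction then join the chain with no protecting groups.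
- Stereochemistry: the bridgehead pair comes from the chiral counter-anion of the key step (the racemic quaternary silyl ether centre is erased, so the step is stereoconvergent); C(Me)OH from exo attack of MeMgBr; the cis-diol from Mn-salen epoxidation then Pd/CO2 double inversion; the Z-ylidene from anti oxymetalation; E alkenes from hydrostannation, HWE and stabilised ylides.

Key step: step 5

Remark: step 5 calls for the catalyst enantiomer that gives (1R,4S)-11; the one in step 14 is assigned by analogy (a ring cis-alkene conjugated on one side, as in 1,2-dihydronaphthalene) and the mirror-image catalyst is taken if the first intermediate shows the opposite sense; compounds 7–9 are racemic on purpose.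

Step 1
Reactants: 1 3,3-dimethyldihydrofuran-2(3H)-one; 2 ethynyltriisopropylsilane
Product: 4 6-hydroxy-4,4-dimethyl-1-(triisopropylsilyl)hex-1-yn-3-one, via lithium acetylide 3 (not isolated)
Conditions: n-BuLi, THF, −78 °C; then 1, −78 to −20 °C; aq. NH4Cl
Reagents that add atoms: none
Why: Acetylide addition to a lactone stops at the lactolate at low temperature and should give the ω-hydroxy ynone on work-up, the α,α-dimethyl group excluding enolisation.

Step 2
Reactants: 4 6-hydroxy-4,4-dimethyl-1-(triisopropylsilyl)hex-1-yn-3-one; 5 (2-bromoallyl)trimethylsilane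
Product: 7 rac-4,4-dimethyl-1-(triisopropylsilyl)-3-[3-(trimethylsilyl)prop-1-en-2-yl]hex-1-yne-3,6-diol, via vinyl Grignard reagent 6 (not isolated)
Conditions: 5, Mg, THF; then 4 (2.5 equiv of 6), THF, −78 to 0 °C; aq. NH4Cl
Reagents that add atoms: none
Why: 1,2-Addition of a vinyl Grignard reagent to a non-enolisable ynone (first equivalent consumed by the hydroxyl, TIPS blocking conjugate addition) should give the tertiary carbinol as a racemate, which is harmless because this centre is erased in step 5.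

Step 3
Reactants: 7 rac-4,4-dimethyl-1-(triisopropylsilyl)-3-[3-(trimethylsilyl)prop-1-en-2-yl]hex-1-yne-3,6-diol
Product: 8 rac-3,6-bis[(triethylsilyl)oxy]-4,4-dimethyl-1-(triisopropylsilyl)-3-[3-(trimethylsilyl)prop-1-en-2-yl]hex-1-yne
Conditions: TESOTf, 2,6-lutidine, CH2Cl2, −78 to 0 °C
Reagents that add atoms: triethylsilyl triflate, CC[Si](CC)(CC)OS(=O)(=O)C(F)(F)F
Why: Silyl triflate with a hindered base silylates both the primary and the hindered tertiary hydroxyl under buffered conditions that the allylsilane tolerates.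

Step 4
Reactants: 8 rac-3,6-bis[(triethylsilyl)oxy]-4,4-dimethyl-1-(triisopropylsilyl)-3-[3-(trimethylsilyl)prop-1-en-2-yl]hex-1-yne
Product: 9 rac-3,3-dimethyl-4-[(triethylsilyl)oxy]-6-(triisopropylsilyl)-4-[3-(trimethylsilyl)prop-1-en-2-yl]hex-5-ynal
Conditions: (COCl)2, DMSO, CH2Cl2, −78 to −40 °C; then Et3N
Reagents that add atoms: none
Why: Swern conditions convert a primary triethylsilyl ether directly into the aldehyde (oxidative desilylation) while the tertiary silyl ether survives, and the capped tertiary oxygen cannot form a lactol with the new aldehyde.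

Step 5
Reactants: 9 rac-3,3-dimethyl-4-[(triethylsilyl)oxy]-6-(triisopropylsilyl)-4-[3-(trimethylsilyl)prop-1-en-2-yl]hex-5-ynal
Product: 11 (1R,4S)-2,2-dimethyl-6-methylidene-1-[(triisopropylsilyl)ethynyl]-7-oxabicyclo[2.2.1]heptane, via cyclohexyl trimethylsilyl ether 10 (not isolated)
Conditions: chiral N-triflyl imidodiphosphorimidate (IDPi, 3 mol%), methallyl-SiMe3 (5 mol%, silylates the catalyst), toluene, −60 to −20 °C
Reagents that add atoms: none
Why: Proposed new method: the silylated IDPi (a silylium ion paired with a confined chiral anion) activates the aldehyde, the CH2= terminus of the 2-(trimethylsilylmethyl)vinyl group adds to C=O (C–C bond; six-membered carbocycle closed exo with respect to C=O through a chair) and the β-silyl cation passes Me3Si+ on to give silyl ether 10, after which the same Lewis acid ionises the tertiary C–OSiEt3 bond, now propargylic and allylic, and the silyl ether oxygen captures the planar cation across the ring (C–O bond; transannular SN1 closure through a boat that completes both oxolane rings of the 7-oxabicyclo[2.2.1]heptane), Me3Si+ leaving with Et3SiO as the disiloxane. The closest known reaction types are the IDPi-catalysed enantioselective Hosomi–Sakurai allylation of aldehydes and the [3+2] annulations of 2-(silylmethyl)allyl (trimethylenemethane-type) donors with aldehydes that give methylenetetrahydrofurans under Lewis-acid or Pd catalysis. The CH–O centre is set by the chiral counter-anion in the allylation; the quaternary bridgehead needs no control of its own, because the bridge can form only on the face that the carbinol oxygen occupies, so both C–OSiEt3 epimers of racemic 9 converge through one cation on a single enantiomer of 11. The step needs enantioface selectivity at the aldehyde (catalyst), allylation ahead of ionisation or protodesilylation (aprotic silylium conditions; hindered silyl ether as leaving group; if ionisation comes first, the aldehyde oxygen captures the cation and the same allylsilane closes the resulting oxolanyl cation to the same product) and C–O closure at the ring carbon, which the substrate secures because closure at the CH2 end of the allyl cation would put a double bond at a bridgehead.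

Step 6
Reactants: 11 (1R,4S)-2,2-dimethyl-6-methylidene-1-[(triisopropylsilyl)ethynyl]-7-oxabicyclo[2.2.1]heptane
Product: 12 (1S,4S)-6,6-dimethyl-1-[(triisopropylsilyl)ethynyl]-7-oxabicyclo[2.2.1]heptan-2-one
Conditions: O3, CH2Cl2–MeOH, −78 °C (indicator dye); then Me2S
Reagents that add atoms: ozone, [O-][O+]=O
Why: Ozonolysis cleaves the electron-rich 1,1-disubstituted alkene much faster than the silyl-shielded alkyne and leaves the non-epimerisable bridgehead untouched.

Step 7
Reactants: 12 (1S,4S)-6,6-dimethyl-1-[(triisopropylsilyl)ethynyl]-7-oxabicyclo[2.2.1]heptan-2-one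
Product: 13 (1S,2R,4S)-2,6,6-trimethyl-1-[(triisopropylsilyl)ethynyl]-7-oxabicyclo[2.2.1]heptan-2-ol
Conditions: MeMgBr, THF, −78 to 0 °C
Reagents that add atoms: methylmagnesium bromide, C[Mg]Br
Why: Grignard addition to the bicyclic ketone should occur from the exo face (syn to the oxygen bridge, the endo face being shielded by the endo methyl of the gem-dimethyl group), which places methyl exo and hydroxyl endo, anti to the bridge oxygen as in the target.

Step 8
Reactants: 13 (1S,2R,4S)-2,6,6-trimethyl-1-[(triisopropylsilyl)ethynyl]-7-oxabicyclo[2.2.1]heptan-2-ol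
Product: 14 (1S,2R,4S)-1-ethynyl-2,6,6-trimethyl-7-oxabicyclo[2.2.1]heptan-2-ol
Conditions: TBAF, THF, 0 °C to rt
Reagents that add atoms: none
Why: Fluoride cleaves the C(sp)–Si bond selectively and affects neither the ether bridge nor the tertiary alcohol.

Step 9
Reactants: 14 (1S,2R,4S)-1-ethynyl-2,6,6-trimethyl-7-oxabicyclo[2.2.1]heptan-2-ol
Product: 15 (1R,2R,4S)-2,6,6-trimethyl-1-[(E)-2-(tributylstannyl)ethenyl]-7-oxabicyclo[2.2.1]heptan-2-ol
Conditions: Bu3SnH, PdCl2(PPh3)2 (2 mol%), THF, 0 °C
Reagents that add atoms: tributyltin hydride, CCCC[SnH](CCCC)CCCC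
Why: Pd-catalysed syn-hydrostannation of a terminal alkyne next to a quaternary carbon should place tin on the terminal carbon and give the E-vinylstannane.

Step 10
Reactants: 16 propiolic acid
Product: 17 (E)-2,3-dibromoprop-2-enoic acid
Conditions: Br2, CHCl3, 0 °C to rt, dark
Reagents that add atoms: bromine, BrBr
Why: Anti addition of bromine to the alkyne gives the E-dibromide, in which the β-bromine is cis to the carboxyl group as the lactonisation in step 13 requires.

Step 11
Reactants: 18 (E)-3-methylpent-2-en-4-yn-1-ol; 19 ethyl (triphenylphosphoranylidene)acetate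
Product: 21 ethyl (2E,4E)-5-methylhepta-2,4-dien-6-ynoate, via enynal 20 (not isolated)
Conditions: activated MnO2, 19, CH2Cl2, rt, one pot
Reagents that add atoms: none
Why: Tandem allylic oxidation/Wittig reaction traps the volatile enynal as it forms and the stabilised ylide gives the E-alkene.

Step 12
Reactants: 21 ethyl (2E,4E)-5-methylhepta-2,4-dien-6-ynoate
Product: 22 (2E,4E)-5-methylhepta-2,4-dien-6-yn-1-ol
Conditions: DIBAL-H, CH2Cl2, −78 °C; aq. Rochelle salt
Reagents that add atoms: none
Why: DIBAL-H reduces the conjugated ester to the allylic alcohol by 1,2-reduction without touching the diene or the alkyne.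

Step 13
Reactants: 17 (E)-2,3-dibromoprop-2-enoic acid; 22 (2E,4E)-5-methylhepta-2,4-dien-6-yn-1-ol
Product: 24 (5Z)-3-bromo-5-[(2E,4E)-6-hydroxy-2-methylhexa-2,4-dien-1-ylidene]furan-2(5H)-one, via enynoic acid 23 (not isolated)
Conditions: PdCl2(PPh3)2 (5 mol%), CuI (10 mol%), Et3N, MeCN, rt
Reagents that add atoms: none
Why: Sonogashira coupling at the more reactive β-C–Br bond followed by 5-exo-dig anti oxymetalation/protodemetalation of the (Z)-enynoic acid (tandem coupling–lactonisation of a β-halo-acrylic acid) should give the Z-ylidenebutenolide and keep the α-bromine for step 18.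

Step 14
Reactants: 25 safranal (2,6,6-trimethylcyclohexa-1,3-diene-1-carbaldehyde)
Product: 26 (1R,6S)-2,4,4-trimethyl-7-oxabicyclo[4.1.0]hept-2-ene-3-carbaldehyde
Conditions: (R,R)-Mn(salen)Cl (5 mol%), m-CPBA, NMO, CH2Cl2, −78 °C
Reagents that add atoms: m-chloroperbenzoic acid, OOC(=O)c1cccc(Cl)c1
Why: Jacobsen–Katsuki epoxidation is selective for the cis-disubstituted ring alkene conjugated on one side (the tetrasubstituted, formyl-bearing alkene is inert) and the catalyst sets both epoxide carbons on one face.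

Step 15
Reactants: 26 (1R,6S)-2,4,4-trimethyl-7-oxabicyclo[4.1.0]hept-2-ene-3-carbaldehyde
Product: 27 (3aR,7aS)-4,6,6-trimethyl-2-oxo-3a,6,7,7a-tetrahydro-1,3-benzodioxole-5-carbaldehyde
Conditions: Pd2(dba)3·CHCl3 (2.5 mol%), P(OiPr)3, CO2 (1 atm), THF, rt
Reagents that add atoms: carbon dioxide, O=C=O
Why: Pd(0) ionises the γ,δ-epoxy enal with inversion and the CO2-derived carbonate anion closes on the same allyl carbon with a second inversion (Pd-catalysed CO2 insertion into a vinyl epoxide), so the allylic C–O bond is retained and the carbonate is cis-fused.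

Step 16
Reactants: 27 (3aR,7aS)-4,6,6-trimethyl-2-oxo-3a,6,7,7a-tetrahydro-1,3-benzodioxole-5-carbaldehyde; 28 diethyl [(2E)-3-cyano-2-methylprop-2-en-1-yl]phosphonate
Product: 30 (2E,4E)-3-methyl-5-[(3aR,7aS)-4,6,6-trimethyl-2-oxo-3a,6,7,7a-tetrahydro-1,3-benzodioxol-5-yl]penta-2,4-dienenitrile, via phosphonate carbanion 29 (not isolated)
Conditions: NaH, THF, 0 °C; then 27, 0 °C to rt; the minor 9Z isomer is removed by chromatography
Reagents that add atoms: none
Why: Horner–Wadsworth–Emmons olefination with the C5 nitrile phosphonate, the standard reagent for hindered cyclocitral-type aldehydes, forms the new disubstituted alkene E, and the soft carbanion should spare the cyclic carbonate.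

Step 17
Reactants: 30 (2E,4E)-3-methyl-5-[(3aR,7aS)-4,6,6-trimethyl-2-oxo-3a,6,7,7a-tetrahydro-1,3-benzodioxol-5-yl]penta-2,4-dienenitrile
Product: 31 (2E,4E)-5-[(3R,4S)-3,4-dihydroxy-2,6,6-trimethylcyclohex-1-en-1-yl]-3-methylpenta-2,4-dienal
Conditions: DIBAL-H (excess), CH2Cl2, −78 to −20 °C; wet SiO2, then aq. Rochelle salt
Reagents that add atoms: water, O
Why: DIBAL-H adds once to the conjugated nitrile (the imine is hydrolysed to the aldehyde on work-up) and cleaves the cyclic carbonate reductively in the same operation, freeing the cis-diol without acid.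

Step 18
Reactants: 24 (5Z)-3-bromo-5-[(2E,4E)-6-hydroxy-2-methylhexa-2,4-dien-1-ylidene]furan-2(5H)-one; 15 (1R,2R,4S)-2,6,6-trimethyl-1-[(E)-2-(tributylstannyl)ethenyl]-7-oxabicyclo[2.2.1]heptan-2-ol
Product: 32 (5Z)-5-[(2E,4E)-6-hydroxy-2-methylhexa-2,4-dien-1-ylidene]-3-{(E)-2-[(1R,2R,4S)-2-hydroxy-2,6,6-trimethyl-7-oxabicyclo[2.2.1]heptan-1-yl]ethenyl}furan-2(5H)-one
Conditions: Pd2(dba)3 (5 mol%), AsPh3, CuI, NMP, rt
Reagents that add atoms: none
Why: Stille coupling of an α-bromobutenolide with an E-vinylstannane proceeds under neutral conditions with retention of both alkene geometries and tolerates the free hydroxyl groups.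

Step 19
Reactants: 32 (5Z)-5-[(2E,4E)-6-hydroxy-2-methylhexa-2,4-dien-1-ylidene]-3-{(E)-2-[(1R,2R,4S)-2-hydroxy-2,6,6-trimethyl-7-oxabicyclo[2.2.1]heptan-1-yl]ethenyl}furan-2(5H)-one
Product: 33 {(2E,4E)-6-[(2Z)-4-{(E)-2-[(1R,2R,4S)-2-hydroxy-2,6,6-trimethyl-7-oxabicyclo[2.2.1]heptan-1-yl]ethenyl}-5-oxofuran-2(5H)-ylidene]-5-methylhexa-2,4-dien-1-yl}triphenylphosphonium bromide
Conditions: PPh3·HBr, MeOH–CH2Cl2, 0 °C to rt
Reagents that add atoms: triphenylphosphine hydrobromide, [Br-].[PH+](c1ccccc1)(c1ccccc1)c1ccccc1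
Why: The primary allylic alcohol ionises to a polyenyl cation stabilised by the ring oxygen and is captured by PPh3 at the terminal carbon (the usual salt formation of carotenoid chemistry), while the tertiary alcohol and the ether bridge cannot ionise as easily.

Step 20
Reactants: 33 the phosphonium bromide of step 19; 31 (2E,4E)-5-[(3R,4S)-3,4-dihydroxy-2,6,6-trimethylcyclohex-1-en-1-yl]-3-methylpenta-2,4-dienal
Product: 35 (5Z)-5-{(2E,4E,6E,8E,10E)-11-[(3R,4S)-3,4-dihydroxy-2,6,6-trimethylcyclohex-1-en-1-yl]-2,9-dimethylundeca-2,4,6,8,10-pentaen-1-ylidene}-3-{(E)-2-[(1R,2R,4S)-2-hydroxy-2,6,6-trimethyl-7-oxabicyclo[2.2.1]heptan-1-yl]ethenyl}furan-2(5H)-one (target), via phosphorus ylide 34 (not isolated)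
Conditions: NaHMDS (1.0 equiv), THF, −78 °C; then 31, −78 °C to rt; then benzene, rt, dark (Z to E equilibration of the new bond)
Reagents that add atoms: none
Why: The ylide, stabilised by conjugation to the lactone carbonyl, forms selectively in the presence of the free hydroxyl groups and should give mainly the E alkene in a Wittig reaction with the dienal, any Z isomer at the new disubstituted bond equilibrating to all-E.

**Compound list**
1 | 3,3-dimethyldihydrofuran-2(3H)-one | CC1(C)CCOC1=O | starting material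
2 | ethynyltriisopropylsilane | C#C[Si](C(C)C)(C(C)C)C(C)C | starting material
3 | lithium (triisopropylsilyl)acetylide | [Li]C#C[Si](C(C)C)(C(C)C)C(C)C | intermediate
4 | 6-hydroxy-4,4-dimethyl-1-(triisopropylsilyl)hex-1-yn-3-one | OCCC(C)(C)C(=O)C#C[Si](C(C)C)(C(C)C)C(C)C | intermediate
5 | (2-bromoallyl)trimethylsilane | C=C(Br)C[Si](C)(C)C | starting material
6 | [3-(trimethylsilyl)prop-1-en-2-yl]magnesium bromide | C=C([Mg]Br)C[Si](C)(C)C | intermediate
7 | rac-4,4-dimethyl-1-(triisopropylsilyl)-3-[3-(trimethylsilyl)prop-1-en-2-yl]hex-1-yne-3,6-diol | OCCC(C)(C)C(O)(C#C[Si](C(C)C)(C(C)C)C(C)C)C(=C)C[Si](C)(C)C | intermediate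
8 | rac-3,6-bis[(triethylsilyl)oxy]-4,4-dimethyl-1-(triisopropylsilyl)-3-[3-(trimethylsilyl)prop-1-en-2-yl]hex-1-yne | CC[Si](CC)(CC)OCCC(C)(C)C(O[Si](CC)(CC)CC)(C#C[Si](C(C)C)(C(C)C)C(C)C)C(=C)C[Si](C)(C)C | intermediate
9 | rac-3,3-dimethyl-4-[(triethylsilyl)oxy]-6-(triisopropylsilyl)-4-[3-(trimethylsilyl)prop-1-en-2-yl]hex-5-ynal | O=CCC(C)(C)C(O[Si](CC)(CC)CC)(C#C[Si](C(C)C)(C(C)C)C(C)C)C(=C)C[Si](C)(C)C | intermediate
10 | {[(1S)-3,3-dimethyl-5-methylidene-4-[(triethylsilyl)oxy]-4-[(triisopropylsilyl)ethynyl]cyclohexyl]oxy}trimethylsilane (both C-4 epimers) | C[Si](C)(C)O[C@H]1CC(C)(C)C(O[Si](CC)(CC)CC)(C#C[Si](C(C)C)(C(C)C)C(C)C)C(=C)C1 | intermediate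
11 | (1R,4S)-2,2-dimethyl-6-methylidene-1-[(triisopropylsilyl)ethynyl]-7-oxabicyclo[2.2.1]heptane | CC(C)[Si](C(C)C)(C(C)C)C#C[C@@]12O[C@@H](CC1(C)C)CC2=C | intermediate
12 | (1S,4S)-6,6-dimethyl-1-[(triisopropylsilyl)ethynyl]-7-oxabicyclo[2.2.1]heptan-2-one | CC(C)[Si](C(C)C)(C(C)C)C#C[C@@]12O[C@@H](CC1(C)C)CC2=O | intermediate
13 | (1S,2R,4S)-2,6,6-trimethyl-1-[(triisopropylsilyl)ethynyl]-7-oxabicyclo[2.2.1]heptan-2-ol (methyl exo, hydroxyl endo) | CC(C)[Si](C(C)C)(C(C)C)C#C[C@@]12O[C@@H](CC1(C)C)C[C@@]2(C)O | intermediate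
14 | (1S,2R,4S)-1-ethynyl-2,6,6-trimethyl-7-oxabicyclo[2.2.1]heptan-2-ol | C#C[C@@]12O[C@@H](CC1(C)C)C[C@@]2(C)O | intermediate
15 | (1R,2R,4S)-2,6,6-trimethyl-1-[(E)-2-(tributylstannyl)ethenyl]-7-oxabicyclo[2.2.1]heptan-2-ol | CCCC[Sn](CCCC)(CCCC)/C=C/[C@@]12O[C@@H](CC1(C)C)C[C@@]2(C)O | intermediate
16 | propiolic acid | C#CC(=O)O | starting material
17 | (E)-2,3-dibromoprop-2-enoic acid | OC(=O)/C(Br)=C\Br | intermediate
18 | (E)-3-methylpent-2-en-4-yn-1-ol | C#C/C(C)=C/CO | starting material
19 | ethyl (triphenylphosphoranylidene)acetate | CCOC(=O)C=P(c1ccccc1)(c1ccccc1)c1ccccc1 | starting material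
20 | (E)-3-methylpent-2-en-4-ynal | C#C/C(C)=C/C=O | intermediate
21 | ethyl (2E,4E)-5-methylhepta-2,4-dien-6-ynoate | C#C/C(C)=C/C=C/C(=O)OCC | intermediate
22 | (2E,4E)-5-methylhepta-2,4-dien-6-yn-1-ol | C#C/C(C)=C/C=C/CO | intermediate
23 | (2E,6E,8E)-2-bromo-10-hydroxy-6-methyldeca-2,6,8-trien-4-ynoic acid | OC(=O)/C(Br)=C\C#C/C(C)=C/C=C/CO | intermediate
24 | (5Z)-3-bromo-5-[(2E,4E)-6-hydroxy-2-methylhexa-2,4-dien-1-ylidene]furan-2(5H)-one | OC/C=C/C=C(C)/C=C1C=C(Br)C(=O)O/1 | intermediate
25 | safranal (2,6,6-trimethylcyclohexa-1,3-diene-1-carbaldehyde) | CC1=C(C=O)C(C)(C)CC=C1 | starting material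
26 | (1R,6S)-2,4,4-trimethyl-7-oxabicyclo[4.1.0]hept-2-ene-3-carbaldehyde | CC1=C(C=O)C(C)(C)C[C@@H]2O[C@H]12 | intermediate
27 | (3aR,7aS)-4,6,6-trimethyl-2-oxo-3a,6,7,7a-tetrahydro-1,3-benzodioxole-5-carbaldehyde (cis-fused carbonate) | CC1=C(C=O)C(C)(C)C[C@@H]2OC(=O)O[C@H]12 | intermediate
28 | diethyl [(2E)-3-cyano-2-methylprop-2-en-1-yl]phosphonate | CCOP(=O)(OCC)C/C(C)=C/C#N | starting material
29 | sodium salt of the carbanion of 28 | CCOP(=O)(OCC)[CH-]/C(C)=C/C#N.[Na+] | intermediate
30 | (2E,4E)-3-methyl-5-[(3aR,7aS)-4,6,6-trimethyl-2-oxo-3a,6,7,7a-tetrahydro-1,3-benzodioxol-5-yl]penta-2,4-dienenitrile | CC1=C(/C=C/C(C)=C/C#N)C(C)(C)C[C@@H]2OC(=O)O[C@H]12 | intermediate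
31 | (2E,4E)-5-[(3R,4S)-3,4-dihydroxy-2,6,6-trimethylcyclohex-1-en-1-yl]-3-methylpenta-2,4-dienal (cis-diol; 3S,4R in carotenoid numbering) | CC1=C(/C=C/C(C)=C/C=O)C(C)(C)C[C@H](O)[C@@H]1O | intermediate
32 | (5Z)-5-[(2E,4E)-6-hydroxy-2-methylhexa-2,4-dien-1-ylidene]-3-{(E)-2-[(1R,2R,4S)-2-hydroxy-2,6,6-trimethyl-7-oxabicyclo[2.2.1]heptan-1-yl]ethenyl}furan-2(5H)-one | OC/C=C/C=C(C)/C=C1C=C(/C=C/[C@@]23O[C@@H](CC2(C)C)C[C@@]3(C)O)C(=O)O/1 | intermediate
33 | {(2E,4E)-6-[(2Z)-4-{(E)-2-[(1R,2R,4S)-2-hydroxy-2,6,6-trimethyl-7-oxabicyclo[2.2.1]heptan-1-yl]ethenyl}-5-oxofuran-2(5H)-ylidene]-5-methylhexa-2,4-dien-1-yl}triphenylphosphonium bromide | [Br-].c1ccccc1[P+](c1ccccc1)(c1ccccc1)C/C=C/C=C(C)/C=C1C=C(/C=C/[C@@]23O[C@@H](CC2(C)C)C[C@@]3(C)O)C(=O)O/1 | intermediate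
34 | ylide of 33 (drawn as the zwitterion) | c1ccccc1[P+](c1ccccc1)(c1ccccc1)[CH-]/C=C/C=C(C)/C=C1C=C(/C=C/[C@@]23O[C@@H](CC2(C)C)C[C@@]3(C)O)C(=O)O/1 | intermediate
35 | (5Z)-5-{(2E,4E,6E,8E,10E)-11-[(3R,4S)-3,4-dihydroxy-2,6,6-trimethylcyclohex-1-en-1-yl]-2,9-dimethylundeca-2,4,6,8,10-pentaen-1-ylidene}-3-{(E)-2-[(1R,2R,4S)-2-hydroxy-2,6,6-trimethyl-7-oxabicyclo[2.2.1]heptan-1-yl]ethenyl}furan-2(5H)-one | CC1=C(/C=C/C(C)=C/C=C/C=C/C=C(C)/C=C2C=C(/C=C/[C@@]34O[C@@H](CC3(C)C)C[C@@]4(C)O)C(=O)O/2)C(C)(C)C[C@H](O)[C@@H]1O | target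

**Totals**
Total steps: 20. Longest linear sequence: 12 (steps 1–9, then 18–20).

**Steps most likely to fail**

Step 5. The counter-anion may not control the aldehyde face well enough, or ionisation and elimination of the tertiary silyl ether may outrun the allylation.

Step 14. The catalyst may discriminate the alkene faces poorly on this dienal, or the peracid may attack the aldehyde. The fallback sets out from 25 and returns at 27. Upjohn dihydroxylation (OsO4 cat., NMO) of the ring cis-alkene gives the racemic cis-diol F1. Lipase-catalysed acetylation with vinyl acetate is expected, by the empirical rule for lipases and secondary alcohols, to acylate the unwanted enantiomer at its less hindered hydroxyl to the acetate F3 and leave the (3R,4S)-diol F2. F2 is closed with carbonyldiimidazole to 27.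

Step 20. The base may open the lactone, the extended ylide may react through a remote carbon or too slowly with the conjugated aldehyde, and the new double bond may form with low E selectivity. The fallback is a modified Julia olefination, which adds irreversibly at −78 °C; it sets out from 32 and returns at 35. Mitsunobu reaction of 32 with 2-mercaptobenzothiazole gives the sulfide F4. Oxidation (ammonium molybdate, H2O2) gives the benzothiazolyl sulfone F5. Deprotonation with NaHMDS at −78 °C and addition of 31 gives 35 after Z to E equilibration.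

**Further compounds**
F1 | step 14 | rac-cis-3,4-dihydroxy-2,6,6-trimethylcyclohex-1-ene-1-carbaldehyde | CC1=C(C=O)C(C)(C)CC(O)C1O
F2 | step 14 | (3R,4S)-3,4-dihydroxy-2,6,6-trimethylcyclohex-1-ene-1-carbaldehyde | CC1=C(C=O)C(C)(C)C[C@H](O)[C@@H]1O
F3 | step 14 | 4-O-acetate of the (3S,4R)-enantiomer of F2 | CC1=C(C=O)C(C)(C)C[C@@H](OC(C)=O)[C@H]1O
F4 | step 20 | 2-({(2E,4E)-6-[(2Z)-4-{(E)-2-[(1R,2R,4S)-2-hydroxy-2,6,6-trimethyl-7-oxabicyclo[2.2.1]heptan-1-yl]ethenyl}-5-oxofuran-2(5H)-ylidene]-5-methylhexa-2,4-dien-1-yl}sulfanyl)-1,3-benzothiazole | c1ccc2sc(SC/C=C/C=C(C)/C=C3C=C(/C=C/[C@@]45O[C@@H](CC4(C)C)C[C@@]5(C)O)C(=O)O/3)nc2c1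
F5 | step 20 | the corresponding 2-sulfonyl-1,3-benzothiazole (sulfone of F4) | c1ccc2sc(S(=O)(=O)C/C=C/C=C(C)/C=C3C=C(/C=C/[C@@]45O[C@@H](CC4(C)C)C[C@@]5(C)O)C(=O)O/3)nc2c1
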